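**Retrosynthetic overview**
- The acid is freed last by hydrolysing a masked side-chain carboxyl; the exocyclic methylene comes from the C8 ketone by a non-basic methylenation.
- Key late union (C9–C11 bond): the regiodefined enolate of the cis-fused bicyclic ketone is alkylated with a C6 side-chain iodide whose carboxyl is masked as a bicyclic ortho ester.
- The angular methyl (C10) comes from 1,4-addition of Me2CuLi to a bicyclic enone, which gives the cis ring fusion; the enone comes from a Diels–Alder adduct.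
- Ring order: ring B is carried in from cyclohexane-1,3-dione as a 1-vinylcyclohexene ketal; ring A is closed onto it by an enantioselective Diels–Alder reaction with methacrolein, which sets C4 and C5.
- Side chain: (R)-β-butyrolactone is opened with inversion by CH2=CHMgBr/CuBr·SMe2 (sets C13), then ortho ester formation, hydroboration and iodination.

Assumption: the SMILES is taken literally, i.e. a cis-fused decalin with ring-fusion H, angular CH3, the CH3 on the ester carbon and the side chain on one face and CO2CH3 on the other; atom labels in the explanations follow labdane numbering (C4 ester carbon, C5 ring-fusion CH, C8 methylidene carbon, C9 side-chain carbon, C10 angular carbon, C13 side-chain methine; ring A carries the ester, ring B the methylidene).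

**Step 1**
Reactants: 1 cyclohexane-1,3-dione
Product: 2 3-ethoxycyclohex-2-en-1-one
Conditions: EtOH, TsOH·H2O (cat.), PhMe, reflux, Dean–Stark
Reagents that add atoms: ethanol (CCO)
Why: Acid-catalysed enol etherification of the enolised 1,3-dione (vinylogous ester formation) is driven to completion by azeotropic removal of water; no stereocentre is formed.

**Step 2**
Reactants: 2 3-ethoxycyclohex-2-en-1-one
Product: 4 3-vinylcyclohex-2-en-1-one, via tertiary carbinol 3 (not isolated)
Conditions: CH2=CHMgBr, THF, 0 °C; then 1 M HCl, 0 → 23 °C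
Reagents that add atoms: vinylmagnesium bromide (C=C[Mg]Br); water (O)
Why: Stork–Danheiser enone synthesis, in which 1,2-addition of CH2=CHMgBr to the vinylogous ester and acid-promoted ionisation and hydrolysis of the carbinol transpose the carbonyl group and give the 3-substituted enone; no stereocentre.

**Step 3**
Reactants: 4 3-vinylcyclohex-2-en-1-one
Product: 5 7-vinyl-1,4-dioxaspiro[4.5]dec-7-ene
Conditions: HOCH2CH2OH, TsOH·H2O (cat.), PhH, reflux, Dean–Stark; NaHCO3 work-up
Reagents that add atoms: ethane-1,2-diol (OCCO)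
Why: Acid-catalysed ketalisation runs through the dienol ether, which is protonated at the α-carbon, so the ring double bond moves to the β,γ-position (as in the ketalisation of steroidal 4-en-3-ones), stays conjugated to the vinyl group and gives the 1-vinylcyclohexene diene; no stereocentre.

**Step 4**
Reactants: 5 7-vinyl-1,4-dioxaspiro[4.5]dec-7-ene, 6 methacrolein
Product: 7 (1R,8aS)-6,6-(ethylenedioxy)-1-methyl-1,2,3,5,6,7,8,8a-octahydronaphthalene-1-carbaldehyde
Conditions: (3aR)-3,3-diphenyl-1-(o-tolyl)tetrahydro-1H,3H-pyrrolo[1,2-c][1,3,2]oxazaborole (20 mol %) protonated with Tf2NH (20 mol %), CH2Cl2, −78 → −40 °C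
Reagents that add atoms: none
Why: Enantioselective Diels–Alder reaction (Corey-type cationic oxazaborolidine catalysis) that closes ring A, in which the substituted diene terminus bonds to the enal α-carbon (ortho rule), the formyl group is endo so that CHO ends cis to the ring CH2 on C5, and the (R)-catalyst, binding the aldehyde through B–O and formyl C–H···O contacts, leaves only the Si face of the α-carbon open, fixing C4 as R and C5 as S.

**Step 5**
Reactants: 7 (1R,8aS)-6,6-(ethylenedioxy)-1-methyl-1,2,3,5,6,7,8,8a-octahydronaphthalene-1-carbaldehyde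
Product: 8 (1R,8aS)-6,6-(ethylenedioxy)-1-methyl-1,2,3,5,6,7,8,8a-octahydronaphthalene-1-carboxylic acid
Conditions: NaClO2, NaH2PO4, 2-methyl-2-butene, t-BuOH/H2O, 0 → 23 °C
Reagents that add atoms: sodium chlorite ([Na+].[O-]Cl=O)
Why: Pinnick oxidation of the non-enolisable neopentyl aldehyde under phosphate buffer with an HOCl scavenger leaves the ketal, the trisubstituted alkene and both stereocentres untouched.

**Step 6**
Reactants: 8 (1R,8aS)-6,6-(ethylenedioxy)-1-methyl-1,2,3,5,6,7,8,8a-octahydronaphthalene-1-carboxylic acid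
Product: 11 methyl (1R,8aS)-1-methyl-6-oxo-1,2,3,4,6,7,8,8a-octahydronaphthalene-1-carboxylate, via ketal ester 9 (not isolated), via deconjugated enone 10 (not isolated)
Conditions: MeI, K2CO3, DMF, 23 °C; aqueous work-up; then 1 M HCl, THF, 23 °C
Reagents that add atoms: iodomethane (CI); water (O)
Why: SN2 O-methylation of the hindered carboxylate is followed by acid hydrolysis of the ketal and acid-catalysed shift of the β,γ-double bond into conjugation (dienol protonated at C1), under conditions too mild to enolise towards C5, so both stereocentres are kept.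

**Step 7**
Reactants: 11 methyl (1R,8aS)-1-methyl-6-oxo-1,2,3,4,6,7,8,8a-octahydronaphthalene-1-carboxylate
Product: 13 methyl (1R,4aS,8aS)-1,4a-dimethyl-6-(trimethylsilyloxy)-1,2,3,4,4a,7,8,8a-octahydronaphthalene-1-carboxylate, via lithium enolate 12 (not isolated)
Conditions: Me2CuLi (from CuI + 2 MeLi), Et2O, −78 → 0 °C; then Me3SiCl, Et3N, 0 → 23 °C
Reagents that add atoms: lithium dimethylcuprate ([Li+].C[Cu-]C); chlorotrimethylsilane (C[Si](C)(C)Cl)
Why: Conjugate (1,4-) addition of Me2CuLi to the octalone, in which methyl enters C10 axially, anti to the C5–C4 bond and on the face away from the axial ester, gives the cis ring fusion (angular methyl cis to H-5), and silylation fixes the enolate regiospecifically as its silyl enol ether.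

**Step 8**
Reactants: 14 (R)-4-methyloxetan-2-one
Product: 15 (3S)-3-methylpent-4-enoic acid
Conditions: CH2=CHMgBr, CuBr·SMe2 (10 mol %), THF/Me2S, −30 °C; then 1 M HCl
Reagents that add atoms: vinylmagnesium bromide (C=C[Mg]Br)
Why: Copper-catalysed SN2 opening of the β-lactone at the β-carbon (alkyl–oxygen cleavage) proceeds with inversion, so the (R)-lactone gives the (S)-acid, whose spatial arrangement is that of C13 of the target.

**Step 9**
Reactants: 15 (3S)-3-methylpent-4-enoic acid
Product: 16 (3-methyloxetan-3-yl)methyl (3S)-3-methylpent-4-enoate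
Conditions: (3-methyloxetan-3-yl)methanol, N,N'-dicyclohexylcarbodiimide, 4-(dimethylamino)pyridine (cat.), CH2Cl2, 0 → 23 °C
Reagents that add atoms: (3-methyloxetan-3-yl)methanol (CC1(CO)COC1)
Why: Steglich esterification (carbodiimide activation with nucleophilic catalysis) installs the oxetanylmethyl ester without touching the stereocentre.

**Step 10**
Reactants: 16 (3-methyloxetan-3-yl)methyl (3S)-3-methylpent-4-enoate
Product: 17 4-methyl-1-[(2S)-2-methylbut-3-en-1-yl]-2,6,7-trioxabicyclo[2.2.2]octane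
Conditions: BF3·OEt2 (0.25 equiv), CH2Cl2, −15 → 23 °C; then Et3N
Reagents that add atoms: none
Why: Lewis-acid-catalysed rearrangement of the oxetanyl ester (Corey OBO ortho ester formation) masks the carboxyl as a base-stable, non-enolisable, non-electrophilic group for the later enolate alkylation.

**Step 11**
Reactants: 17 4-methyl-1-[(2S)-2-methylbut-3-en-1-yl]-2,6,7-trioxabicyclo[2.2.2]octane
Product: 19 (3R)-3-methyl-4-(4-methyl-2,6,7-trioxabicyclo[2.2.2]octan-1-yl)butan-1-ol, via alkylborane 18 (not isolated)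
Conditions: 9-borabicyclo[3.3.1]nonane (9-BBN), THF, 0 → 23 °C; then NaOH, H2O2, 0 °C
Reagents that add atoms: hydrogen peroxide (OO)
Why: Anti-Markovnikov hydroboration of the terminal alkene with the bulky dialkylborane and alkaline peroxide oxidation give the primary alcohol, the ortho ester being stable to base and the stereocentre not involved (its descriptor changes only by priority).

**Step 12**
Reactants: 19 (3R)-3-methyl-4-(4-methyl-2,6,7-trioxabicyclo[2.2.2]octan-1-yl)butan-1-ol
Product: 20 1-[(2S)-4-iodo-2-methylbutyl]-4-methyl-2,6,7-trioxabicyclo[2.2.2]octane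
Conditions: I2, PPh3, imidazole, CH2Cl2, 0 °C
Reagents that add atoms: iodine (II)
Why: Appel-type iodination (Garegg–Samuelsson conditions) converts the primary alcohol into the iodide by SN2 displacement of the oxyphosphonium group, with imidazole buffering the acid-sensitive ortho ester.

**Step 13**
Reactants: 13 methyl (1R,4aS,8aS)-1,4a-dimethyl-6-(trimethylsilyloxy)-1,2,3,4,4a,7,8,8a-octahydronaphthalene-1-carboxylate, 20 1-[(2S)-4-iodo-2-methylbutyl]-4-methyl-2,6,7-trioxabicyclo[2.2.2]octane
Product: 22 methyl (1R,4aS,5R,8aS)-1,4a-dimethyl-5-[(3R)-3-methyl-4-(4-methyl-2,6,7-trioxabicyclo[2.2.2]octan-1-yl)butyl]-6-oxodecahydronaphthalene-1-carboxylate, via ammonium enolate 21 (not isolated)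
Conditions: BnMe3NF (anhydrous), 4 Å molecular sieves, THF, 0 → 23 °C
Reagents that add atoms: none
Why: Fluoride cleavage of the silyl enol ether gives a regiodefined, highly nucleophilic ammonium enolate that is C-alkylated by the primary iodide (SN2, Kuwajima–Nakamura type), the electrophile reaching C9 on the convex face of the cis-decalin, anti to the axial ring-A carbon C1 on the neighbouring quaternary centre and hence syn to the angular methyl, which sets C9 and joins the two fragments.

**Step 14**
Reactants: 22 methyl (1R,4aS,5R,8aS)-1,4a-dimethyl-5-[(3R)-3-methyl-4-(4-methyl-2,6,7-trioxabicyclo[2.2.2]octan-1-yl)butyl]-6-oxodecahydronaphthalene-1-carboxylate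
Product: 24 methyl (1R,4aR,5S,8aS)-5-{(3R)-5-[3-hydroxy-2-(hydroxymethyl)-2-methylpropoxy]-3-methyl-5-oxopentyl}-1,4a-dimethyl-6-methylidenedecahydronaphthalene-1-carboxylate, via ortho ester olefin 23 (not isolated)
Conditions: Zn, CH2Br2, TiCl4 (reagent preformed in THF), CH2Cl2, 0 → 23 °C; then 0.5 M HCl, THF, 0 °C, 15 min
Reagents that add atoms: dibromomethane (BrCBr); water (O)
Why: Lombardo methylenation (Zn/CH2Br2/TiCl4) is non-basic, so the epimerisable α-centre C9 is preserved and the esters are left alone, and the dilute-acid work-up opens the ortho ester to its diol monoester.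

**Step 15**
Reactants: 24 methyl (1R,4aR,5S,8aS)-5-{(3R)-5-[3-hydroxy-2-(hydroxymethyl)-2-methylpropoxy]-3-methyl-5-oxopentyl}-1,4a-dimethyl-6-methylidenedecahydronaphthalene-1-carboxylate
Product: 25 (3R)-5-[(1S,4aS,5R,8aR)-5-(methoxycarbonyl)-5,8a-dimethyl-2-methylidenedecahydronaphthalen-1-yl]-3-methylpentanoic acid
Conditions: LiOH, THF/H2O, 0 → 23 °C; then 1 M HCl to pH 3
Reagents that add atoms: lithium hydroxide ([Li+].[OH-])
Why: Saponification cleaves the unhindered primary side-chain ester while the α-quaternary, neopentyl-type ring methyl ester reacts far more slowly and survives, giving the target mono-acid.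

**Compound list**
1 | cyclohexane-1,3-dione | O=C1CCCC(=O)C1 | starting material
2 | 3-ethoxycyclohex-2-en-1-one | CCOC1=CC(=O)CCC1 | intermediate
3 | 3-ethoxy-1-vinylcyclohex-2-en-1-ol (racemic tertiary carbinol) | CCOC1=CC(O)(C=C)CCC1 | intermediate
4 | 3-vinylcyclohex-2-en-1-one | C=CC1=CC(=O)CCC1 | intermediate
5 | 7-vinyl-1,4-dioxaspiro[4.5]dec-7-ene | C=CC1=CCCC2(C1)OCCO2 | intermediate
6 | methacrolein (2-methylprop-2-enal) | CC(=C)C=O | starting material
7 | (1R,8aS)-6,6-(ethylenedioxy)-1-methyl-1,2,3,5,6,7,8,8a-octahydronaphthalene-1-carbaldehyde | O=C[C@]1(C)CCC=C2CC3(OCCO3)CC[C@H]12 | intermediate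
8 | (1R,8aS)-6,6-(ethylenedioxy)-1-methyl-1,2,3,5,6,7,8,8a-octahydronaphthalene-1-carboxylic acid | OC(=O)[C@]1(C)CCC=C2CC3(OCCO3)CC[C@H]12 | intermediate
9 | methyl (1R,8aS)-6,6-(ethylenedioxy)-1-methyl-1,2,3,5,6,7,8,8a-octahydronaphthalene-1-carboxylate | COC(=O)[C@]1(C)CCC=C2CC3(OCCO3)CC[C@H]12 | intermediate
10 | methyl (1R,8aS)-1-methyl-6-oxo-1,2,3,5,6,7,8,8a-octahydronaphthalene-1-carboxylate | COC(=O)[C@]1(C)CCC=C2CC(=O)CC[C@H]12 | intermediate
11 | methyl (1R,8aS)-1-methyl-6-oxo-1,2,3,4,6,7,8,8a-octahydronaphthalene-1-carboxylate | COC(=O)[C@]1(C)CCCC2=CC(=O)CC[C@H]12 | intermediate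
12 | lithium (4aS,5R,8aS)-5-(methoxycarbonyl)-5,8a-dimethyl-3,4,4a,5,6,7,8,8a-octahydronaphthalen-2-olate | COC(=O)[C@]1(C)CCC[C@]2(C)C=C([O-])CC[C@H]12.[Li+] | intermediate
13 | methyl (1R,4aS,8aS)-1,4a-dimethyl-6-(trimethylsilyloxy)-1,2,3,4,4a,7,8,8a-octahydronaphthalene-1-carboxylate | COC(=O)[C@]1(C)CCC[C@]2(C)C=C(O[Si](C)(C)C)CC[C@H]12 | intermediate
14 | (R)-4-methyloxetan-2-one ((R)-β-butyrolactone) | C[C@@H]1CC(=O)O1 | starting material
15 | (3S)-3-methylpent-4-enoic acid | C=C[C@@H](C)CC(=O)O | intermediate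
16 | (3-methyloxetan-3-yl)methyl (3S)-3-methylpent-4-enoate | C=C[C@@H](C)CC(=O)OCC1(C)COC1 | intermediate
17 | 4-methyl-1-[(2S)-2-methylbut-3-en-1-yl]-2,6,7-trioxabicyclo[2.2.2]octane | C=C[C@@H](C)CC12OCC(C)(CO1)CO2 | intermediate
18 | 9-[(3R)-3-methyl-4-(4-methyl-2,6,7-trioxabicyclo[2.2.2]octan-1-yl)butyl]-9-borabicyclo[3.3.1]nonane | B1(CC[C@@H](C)CC34OCC(C)(CO3)CO4)C2CCCC1CCC2 | intermediate
19 | (3R)-3-methyl-4-(4-methyl-2,6,7-trioxabicyclo[2.2.2]octan-1-yl)butan-1-ol | OCC[C@@H](C)CC12OCC(C)(CO1)CO2 | intermediate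
20 | 1-[(2S)-4-iodo-2-methylbutyl]-4-methyl-2,6,7-trioxabicyclo[2.2.2]octane | ICC[C@@H](C)CC12OCC(C)(CO1)CO2 | intermediate
21 | benzyltrimethylammonium (4aS,5R,8aS)-5-(methoxycarbonyl)-5,8a-dimethyl-3,4,4a,5,6,7,8,8a-octahydronaphthalen-2-olate | COC(=O)[C@]1(C)CCC[C@]2(C)C=C([O-])CC[C@H]12.C[N+](C)(C)Cc1ccccc1 | intermediate
22 | methyl (1R,4aS,5R,8aS)-1,4a-dimethyl-5-[(3R)-3-methyl-4-(4-methyl-2,6,7-trioxabicyclo[2.2.2]octan-1-yl)butyl]-6-oxodecahydronaphthalene-1-carboxylate | O=C1CC[C@H]2[C@](C)(CCC[C@@]2(C)C(=O)OC)[C@H]1CC[C@@H](C)CC34OCC(C)(CO3)CO4 | intermediate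
23 | methyl (1R,4aR,5S,8aS)-1,4a-dimethyl-5-[(3R)-3-methyl-4-(4-methyl-2,6,7-trioxabicyclo[2.2.2]octan-1-yl)butyl]-6-methylidenedecahydronaphthalene-1-carboxylate | C=C1CC[C@H]2[C@](C)(CCC[C@@]2(C)C(=O)OC)[C@H]1CC[C@@H](C)CC34OCC(C)(CO3)CO4 | intermediate
24 | methyl (1R,4aR,5S,8aS)-5-{(3R)-5-[3-hydroxy-2-(hydroxymethyl)-2-methylpropoxy]-3-methyl-5-oxopentyl}-1,4a-dimethyl-6-methylidenedecahydronaphthalene-1-carboxylate | C=C1CC[C@H]2[C@](C)(CCC[C@@]2(C)C(=O)OC)[C@H]1CC[C@@H](C)CC(=O)OCC(C)(CO)CO | intermediate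
25 | (3R)-5-[(1S,4aS,5R,8aR)-5-(methoxycarbonyl)-5,8a-dimethyl-2-methylidenedecahydronaphthalen-1-yl]-3-methylpentanoic acid | C=C1CC[C@H]2[C@](C)(CCC[C@@]2(C)C(=O)OC)[C@H]1CC[C@@H](C)CC(=O)O | target

**Totals**
Total step count: 15. Longest linear sequence: 10 steps (steps 1–7 and 13–15); the side-chain branch is steps 8–12.

**Steps most likely to fail, with fallbacks**

Step 3 (ketalisation with double-bond shift) may stop at the conjugated ketal or polymerise the dienone. The fallback sets out from 4. The extended dienolate is formed with KOt-Bu (THF/t-BuOH, −20 °C) and protonated kinetically at the α-carbon (AcOH, −78 °C) to give the deconjugated 3-vinylcyclohex-3-en-1-one F1. F1 is then ketalised under non-equilibrating conditions (Me3SiOCH2CH2OSiMe3, Me3SiOTf cat., CH2Cl2, −78 °C), which comes back to the route at 5.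

Step 4 (regio-, endo- and enantioselectivity with an acid-sensitive diene) may give low selectivity or ketal cleavage. The fallback sets out from 5 and 6. The cycloaddition is run with an achiral Lewis acid (Me2AlCl, CH2Cl2, −78 °C) to the racemic endo aldehyde F2, which is oxidised as in step 5 to the racemic acid F3. F3 is resolved by crystallising the 1-phenylethanaminium salt F4 of the (1R,8aS)-acid; a single enantiomer of the amine is used, chosen so that this salt is the less soluble one. Brief treatment with cold 1 M KHSO4 comes back to the route at 8.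

Step 13 (C-alkylation of a hindered enolate next to a quaternary carbon with an unactivated iodide) may give O-alkylation, elimination or low conversion. The fallback sets out from 11 and 19. Alcohol 19 is oxidised (SO3·pyridine, DMSO, Et3N) to the side-chain aldehyde F5. The Me2CuLi addition of step 7 is repeated on 11 and enolate 12 is intercepted at −78 °C with F5 (tandem conjugate addition–aldol, C–C bond again formed on the convex face) to give the β-hydroxy ketone F6 as a mixture of carbinol epimers. F6 is converted into the phenyl thionocarbonate F7 (PhOC(S)Cl, pyridine, 4-(dimethylamino)pyridine) and deoxygenated by Barton–McCombie reduction (Bu3SnH, azobisisobutyronitrile, PhMe, 80 °C), which comes back to the route at 22 without touching the α-stereocentre.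

**Further compounds**
F1 | step 3 | 3-vinylcyclohex-3-en-1-one | C=CC1=CCCC(=O)C1
F2 | step 4 | racemic (1R,8aS)/(1S,8aR)-6,6-(ethylenedioxy)-1-methyl-1,2,3,5,6,7,8,8a-octahydronaphthalene-1-carbaldehyde | O=C[C@]1(C)CCC=C2CC3(OCCO3)CC[C@H]12.O=C[C@@]1(C)CCC=C2CC3(OCCO3)CC[C@@H]12
F3 | step 4 | racemic (1R,8aS)/(1S,8aR)-6,6-(ethylenedioxy)-1-methyl-1,2,3,5,6,7,8,8a-octahydronaphthalene-1-carboxylic acid | OC(=O)[C@]1(C)CCC=C2CC3(OCCO3)CC[C@H]12.OC(=O)[C@@]1(C)CCC=C2CC3(OCCO3)CC[C@@H]12
F4 | step 4 | 1-phenylethanaminium (1R,8aS)-6,6-(ethylenedioxy)-1-methyl-1,2,3,5,6,7,8,8a-octahydronaphthalene-1-carboxylate (the structure does not show the hand of the amine) | CC([NH3+])c1ccccc1.[O-]C(=O)[C@]1(C)CCC=C2CC3(OCCO3)CC[C@H]12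
F5 | step 13 | (3R)-3-methyl-4-(4-methyl-2,6,7-trioxabicyclo[2.2.2]octan-1-yl)butanal | O=CC[C@@H](C)CC12OCC(C)(CO1)CO2
F6 | step 13 | methyl (1R,4aS,5S,8aS)-5-[(3R)-1-hydroxy-3-methyl-4-(4-methyl-2,6,7-trioxabicyclo[2.2.2]octan-1-yl)butyl]-1,4a-dimethyl-6-oxodecahydronaphthalene-1-carboxylate (carbinol epimers) | O=C1CC[C@H]2[C@](C)(CCC[C@@]2(C)C(=O)OC)[C@H]1C(O)C[C@@H](C)CC34OCC(C)(CO3)CO4
F7 | step 13 | methyl (1R,4aS,5S,8aS)-1,4a-dimethyl-5-[(3R)-3-methyl-4-(4-methyl-2,6,7-trioxabicyclo[2.2.2]octan-1-yl)-1-(phenoxycarbonothioyloxy)butyl]-6-oxodecahydronaphthalene-1-carboxylate (carbinol epimers) | O=C1CC[C@H]2[C@](C)(CCC[C@@]2(C)C(=O)OC)[C@H]1C(OC(=S)Oc1ccccc1)C[C@@H](C)CC34OCC(C)(CO3)CO4
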